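The numbers are assumed, and the outcome is calculated.

At the first moment in a closed flask like larch, substrate and coupling partner still stand at their whole charge, and that is when you can time one turn of the catalyst.

    coupling partner + free catalyst → catalyst intermediate A (k1 = 21 /M/min)
    catalyst intermediate A → catalyst intermediate B (k2 = 3.7 /min)
    substrate + catalyst intermediate B ⇌ catalyst intermediate C (K3 = 660 /M, k3 = 660 /M/min)
    catalyst intermediate C → free catalyst + target (k4 = 27 /min)
    2 catalyst intermediate A ⇌ resting dimer, settled at all times (K5 = 3200 /M)
    substrate + target → side product (k6 = 0.021 /M/min)

| flask | substrate | coupling partner | free catalyst | time | remark |
|---|---|---|---|---|---|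
| oak | 0.050 M (fed, over 4.00 h) | 0.100 M | 0.10 mM | 5.0 h | a stirred flask in which substrate is dosed at a steady rate over 4.00 h without added volume, worked up at 5.0 h |
| alder | 0.050 M | 0.100 M | 0.10 mM |  | one stirred flow tank at steady state, fed with the mixture as stated, mean residence time 5.0 h |
| birch | 0.050 M | 0.100 M | 0.10 mM |  | a single well-mixed tank run continuously and read at steady state, 50.0 h in it on average |
| larch | 0.050 M | 0.100 M | 0.10 mM | 5.0 h | a closed flask charged with all of it at once and left for 5.0 h |

- percent here means substrate units held: one side product counts as two
- a doubled species enters its step squared and goes two at a time
- the stated concentrations are those of everything mixed, before any reaction; amounts are the same in each set-up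
- the feed brings no volume worth counting
- run time (oak): 5.0 h

* the set-up with the highest amount of target at the outlet or at the end, in percent of the substrate put in ("none" if the first two lie within 2 percentage points) (oak / alder / birch / larch / none)
* amount of target at the outlet or at the end, in percent of the substrate put in, oak
* amount of target at the outlet or at the end, in percent of the substrate put in, alder
* amount of target at the outlet or at the end, in percent of the substrate put in, birch
* amount of target at the outlet or at the end, in percent of the substrate put in, larch

A turn is a chain of waits. Free catalyst waits 0.476 min for coupling partner, catalyst intermediate A takes 0.270 min to become catalyst intermediate B, which waits 0.0303 min for substrate, and catalyst intermediate C takes 0.0370 min to release target. The first wait is longer than any other, but the second is of like size, so neither step alone sets the pace. I leave the resting dimer and the side step out of this sum, and the waits add to a cycle of 0.814 min.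

The charge asks 500 turns of each catalyst. Multiply that by the cycle and you have the clearing time, the time the catalyst needs to turn the whole charge once at a given cycle: 6.78 h at the charge levels.

Now read the recipes against it, in powers of ten. The rows for oak, alder and larch give 5.0 h, which stands −0.132 powers of ten from the clearing time, a fraction of 73.7%. The cycle lengthens as levels fall, so I expect target below that fraction in these three rows. Larch starts at the full pace. Oak starts short of substrate, and alder works throughout at its outlet levels, so I rank them in that order. The birch row gives 50.0 h, at 0.868 powers of ten, a whole power higher, so I expect it to turn nearly the whole charge.

The forecast named birch, said “birch is far ahead”, and gave oak 54.5%, alder 49%, birch 95.5% and larch 56.3%.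

The simulation gives birch as best, with oak 52.9%, alder 49.1%, birch 95.5% and larch 56.2%.

Take the back-mixing and the longer stay out of birch together, and its target falls from 95.5% to 56.2%. The alder tank holds coupling partner at 72.4% of its charge and substrate at 38.9%, so the cycle reads 1.04 min, and the clearing time 8.69 h, of which the stay covers 57.5%. The birch tank holds coupling partner at 51.2% of its charge and substrate at 0.640%, so its cycle reads 5.97 min, and its clearing time 49.8 h matches the stay, with target at 95.5%.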